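**Plan**
- Cembrane numbering: C1 is the ring-fusion CH, C15(=C17)–C16 the acrylate unit, and the carbocycle runs C1–C14 with the oxirane at C3/C4, carbinols at C6 and C11, the Z-alkene C7=C8 and the oxygenated quaternary C12. Enabling feature: O6 and O11 lie 1,6 to each other across C7=C8, so a single silicon atom bridging them puts that alkene into a nine-membered 1,3-dioxa-2-silacycle, which tolerates only the Z geometry.
- Retrosynthetic cuts, in order: oxirane oxygen at C3/C4; lactone bond C16(=O)–O12; C13–C14 (sulfone carbanion onto the C12/C13 oxirane); C7=C8 (tethered metathesis); the two Si–O bonds. This leaves a C1–C7 sulfone carbinol (fragment A) and a C8–C13 epoxy carbinol (fragment B).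
- Forward: fragments A and B are joined as a mixed diisopropylsilaketal; metathesis closes the nine-membered silacycle; C13–C14 closure gives the fourteen-membered carbocycle; the seven-membered lactone follows, then the oxirane, then loss of silicon.
- Stereochemistry: C1 from BINAP–rhodium conjugate alkenylation; 3Z from the Still–Wittig rearrangement; C6 from amino-alcohol-catalysed vinylzinc addition; C11/C12 from Sharpless kinetic resolution followed by Mitsunobu inversion; 7Z from the ring; C3/C4 from Shi epoxidation.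

Key step: step 19

Remark: the target is read from its SMILES as (1S,3R,4S,6R,7Z,11R,12R) in this numbering; C2 and C5 are cis on the oxirane, so the precursor alkene must be 3Z, and O4 is 1,3-syn to O6.

**Route**

Step 1
Reactants: 1 2,3-dibromopropene; 2 4-methoxybenzyl alcohol
Product: 3 1-{[(2-bromoprop-2-en-1-yl)oxy]methyl}-4-methoxybenzene
Conditions: NaH, Bu4NI (cat.), THF, 0 °C to rt
Reagents that add atoms: none
Why: Williamson ether synthesis; the alkoxide should displace only the allylic bromide, the vinylic bromide being inert to SN2.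

Step 2
Reactants: 3 1-{[(2-bromoprop-2-en-1-yl)oxy]methyl}-4-methoxybenzene
Product: 4 2-{3-[(4-methoxybenzyl)oxy]prop-1-en-2-yl}-4,4,5,5-tetramethyl-1,3,2-dioxaborolane
Conditions: B2pin2, PdCl2(PPh3)2 (3 mol %), PPh3, KOPh, toluene, 50 °C
Reagents that add atoms: bis(pinacolato)diboron, CC1(C)OB(OC1(C)C)B1OC(C)(C)C(C)(C)O1
Why: Miyaura borylation of a 1-alkenyl bromide; it avoids a 2-lithioallyl ether, which could expel the alkoxide to give an allene.

Step 3
Reactants: 5 (tert-butyldimethylsilyloxy)acetaldehyde; 6 ethyl (triphenylphosphoranylidene)acetate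
Product: 7 ethyl (E)-4-[(tert-butyldimethylsilyl)oxy]but-2-enoate
Conditions: CH2Cl2, rt
Reagents that add atoms: none
Why: Wittig olefination with a stabilised ylide, which should give the E-enoate needed as conjugate acceptor.

Step 4
Reactants: 7 ethyl (E)-4-[(tert-butyldimethylsilyl)oxy]but-2-enoate; 4 2-{3-[(4-methoxybenzyl)oxy]prop-1-en-2-yl}-4,4,5,5-tetramethyl-1,3,2-dioxaborolane
Product: 8 ethyl (3S)-3-{[(tert-butyldimethylsilyl)oxy]methyl}-4-{[(4-methoxybenzyl)oxy]methyl}pent-4-enoate
Conditions: Rh(acac)(C2H4)2 (3 mol %), (R)-BINAP, K3PO4 (aq.), dioxane/H2O 10:1, 60 °C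
Reagents that add atoms: none
Why: Hayashi–Miyaura reaction; the alkenylrhodium–BINAP species should insert the E-enoate on the α-re face (the (R)-ligand, chosen by the established face model for BINAP–rhodium additions to enones and enoates), setting C1 as S, and the silyloxy group sits γ to the metal so no β-elimination is open.

Step 5
Reactants: 8 ethyl (3S)-3-{[(tert-butyldimethylsilyl)oxy]methyl}-4-{[(4-methoxybenzyl)oxy]methyl}pent-4-enoate
Product: 9 (3S)-3-{[(tert-butyldimethylsilyl)oxy]methyl}-4-{[(4-methoxybenzyl)oxy]methyl}pent-4-enal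
Conditions: iBu2AlH (1.1 equiv), CH2Cl2, −78 °C; Rochelle salt work-up
Reagents that add atoms: none
Why: partial ester reduction; the aluminium hemiacetal is stable at −78 °C and releases the aldehyde only on work-up, and the β-stereocentre cannot epimerise.

Step 6
Reactants: 9 (3S)-3-{[(tert-butyldimethylsilyl)oxy]methyl}-4-{[(4-methoxybenzyl)oxy]methyl}pent-4-enal
Product: 10 (5S)-5-{[(tert-butyldimethylsilyl)oxy]methyl}-6-{[(4-methoxybenzyl)oxy]methyl}-2-methylhepta-1,6-dien-3-ol (both C3 epimers)
Conditions: CH2=C(CH3)MgBr, THF, −78 to 0 °C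
Reagents that add atoms: isopropenylmagnesium bromide, C=C(C)[Mg]Br
Why: Grignard 1,2-addition; the new carbinol centre needs no control because it is destroyed in the rearrangement of step 8.

Step 7
Reactants: 10 (5S)-5-{[(tert-butyldimethylsilyl)oxy]methyl}-6-{[(4-methoxybenzyl)oxy]methyl}-2-methylhepta-1,6-dien-3-ol
Product: 11 tributyl{[((5S)-5-{[(tert-butyldimethylsilyl)oxy]methyl}-6-{[(4-methoxybenzyl)oxy]methyl}-2-methylhepta-1,6-dien-3-yl)oxy]methyl}stannane
Conditions: KH, THF, 0 °C; Bu3SnCH2I, 18-crown-6 (cat.), rt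
Reagents that add atoms: tributyl(iodomethyl)stannane, CCCC[Sn](CCCC)(CCCC)CI
Why: Williamson alkylation of the potassium alkoxide by the iodomethylstannane, the standard entry to a Still–Wittig substrate; no carbon acid in 10 competes.

Step 8
Reactants: 11 tributyl{[((5S)-5-{[(tert-butyldimethylsilyl)oxy]methyl}-6-{[(4-methoxybenzyl)oxy]methyl}-2-methylhepta-1,6-dien-3-yl)oxy]methyl}stannane
Product: 13 (3Z,6S)-6-{[(tert-butyldimethylsilyl)oxy]methyl}-7-{[(4-methoxybenzyl)oxy]methyl}-3-methylocta-3,7-dien-1-ol, via lithiomethyl ether 12 (not isolated)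
Conditions: n-BuLi, THF, −78 to −40 °C; H2O
Reagents that add atoms: none
Why: Still–Wittig [2,3]-sigmatropic rearrangement; tin–lithium exchange gives the unstabilised α-alkoxymethyllithium, whose early envelope transition state places the carbinol substituent pseudo-axial, away from the vinylic methyl, so the trisubstituted 3,4-alkene should form Z.

Step 9
Reactants: 13 (3Z,6S)-6-{[(tert-butyldimethylsilyl)oxy]methyl}-7-{[(4-methoxybenzyl)oxy]methyl}-3-methylocta-3,7-dien-1-ol
Product: 14 (3Z,6S)-6-{[(tert-butyldimethylsilyl)oxy]methyl}-7-{[(4-methoxybenzyl)oxy]methyl}-3-methylocta-3,7-dienal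
Conditions: Dess–Martin periodinane, NaHCO3, CH2Cl2, 0 °C; crude product used at once
Reagents that add atoms: none
Why: Dess–Martin oxidation under buffered, non-basic conditions, so that the β,γ-unsaturated aldehyde should not slip into conjugation.

Step 10
Reactants: 14 (3Z,6S)-6-{[(tert-butyldimethylsilyl)oxy]methyl}-7-{[(4-methoxybenzyl)oxy]methyl}-3-methylocta-3,7-dienal
Product: 15 (3R,5Z,8S)-8-{[(tert-butyldimethylsilyl)oxy]methyl}-9-{[(4-methoxybenzyl)oxy]methyl}-5-methyldeca-1,5,9-trien-3-ol
Conditions: Zn(CH=CH2)2, (S)-diphenyl(1-methylpyrrolidin-2-yl)methanol (10 mol %), toluene/Et2O, −20 to 0 °C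
Reagents that add atoms: divinylzinc, C=C[Zn]C=C
Why: amino-alcohol-catalysed enantioselective addition of a vinylzinc to an aldehyde; the (S)-prolinol-derived zinc alkoxide should deliver vinyl to the si face, as in dialkylzinc additions with this ligand, giving the R carbinol (C6) without basic conditions.

Step 11
Reactants: 15 (3R,5Z,8S)-8-{[(tert-butyldimethylsilyl)oxy]methyl}-9-{[(4-methoxybenzyl)oxy]methyl}-5-methyldeca-1,5,9-trien-3-ol
Product: 16 (2S,4Z,7R)-2-{3-[(4-methoxybenzyl)oxy]prop-1-en-2-yl}-5-methylnona-4,8-diene-1,7-diol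
Conditions: Bu4NF, THF, 0 °C to rt
Reagents that add atoms: none
Why: fluoride cleavage of the primary silyl ether; the benzyl-type ether and the alkenes are untouched.

Step 12
Reactants: 16 (2S,4Z,7R)-2-{3-[(4-methoxybenzyl)oxy]prop-1-en-2-yl}-5-methylnona-4,8-diene-1,7-diol
Product: 17 (3R,5Z,8S)-8-(iodomethyl)-9-{[(4-methoxybenzyl)oxy]methyl}-5-methyldeca-1,5,9-trien-3-ol
Conditions: I2 (1.05 equiv), PPh3, imidazole, CH2Cl2, 0 °C
Reagents that add atoms: iodine, II
Why: Appel-type iodination (Garegg–Samuelsson conditions); with one equivalent at 0 °C the primary hydroxyl should react well ahead of the secondary allylic one.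

Step 13
Reactants: 17 (3R,5Z,8S)-8-(iodomethyl)-9-{[(4-methoxybenzyl)oxy]methyl}-5-methyldeca-1,5,9-trien-3-ol
Product: 18 (3R,5Z,8S)-9-{[(4-methoxybenzyl)oxy]methyl}-5-methyl-8-[(phenylsulfonyl)methyl]deca-1,5,9-trien-3-ol (fragment A)
Conditions: PhSO2Na, Bu4NI (cat.), DMF, 60 °C
Reagents that add atoms: sodium benzenesulfinate, [Na+].[O-]S(=O)c1ccccc1
Why: SN2 S-alkylation of the sulfinate by the primary iodide; the sulfone is introduced only now because steps 7 and 8 would deprotonate it.

Step 14
Reactants: 19 4-bromo-2-methylbut-1-ene; 20 methacrolein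
Product: 22 2,6-dimethylhepta-1,6-dien-3-ol (racemic), via Grignard reagent 21 (not isolated)
Conditions: Mg, THF, rt; then 20, −78 to 0 °C
Reagents that add atoms: none
Why: Grignard formation and 1,2-addition to the enal give the racemic 2-substituted allylic alcohol in one operation.

Step 15
Reactants: 22 2,6-dimethylhepta-1,6-dien-3-ol
Product: 23 (1S)-4-methyl-1-[(2R)-2-methyloxiran-2-yl]pent-4-en-1-ol
Conditions: Ti(OiPr)4 (10 mol %), L-(+)-diisopropyl tartrate (15 mol %), t-BuOOH (0.55 equiv), 4 Å molecular sieves, CH2Cl2, −20 °C; stopped near half conversion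
Reagents that add atoms: tert-butyl hydroperoxide, CC(C)(C)OO
Why: Sharpless kinetic resolution; with the L-(+)-tartrate the (S)-alcohol should be epoxidised faster and give the erythro epoxy alcohol (sets C12 as R), while the isolated methallyl alkene is inert to the titanium–tartrate peroxide.

Step 16
Reactants: 23 (1S)-4-methyl-1-[(2R)-2-methyloxiran-2-yl]pent-4-en-1-ol
Product: 24 (1R)-4-methyl-1-[(2R)-2-methyloxiran-2-yl]pent-4-en-1-yl 4-nitrobenzoate
Conditions: 4-O2NC6H4CO2H, PPh3, DIAD, toluene, 0 °C to rt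
Reagents that add atoms: 4-nitrobenzoic acid, OC(=O)c1ccc(cc1)[N+](=O)[O-]
Why: Mitsunobu inversion; SN2 displacement of the oxyphosphonium by the carboxylate inverts C11 (S to R), turning the erythro into the required threo pattern, and the tied-back oxiranyl neighbour hinders less than an open quaternary centre.

Step 17
Reactants: 24 (1R)-4-methyl-1-[(2R)-2-methyloxiran-2-yl]pent-4-en-1-yl 4-nitrobenzoate
Product: 25 (1R)-4-methyl-1-[(2R)-2-methyloxiran-2-yl]pent-4-en-1-ol (fragment B)
Conditions: K2CO3, MeOH, 0 °C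
Reagents that add atoms: none
Why: methanolysis of the activated benzoate; at 0 °C the secondary alkoxide should not attack the fully substituted oxirane carbon (no Payne rearrangement).

Step 18
Reactants: 25 (1R)-4-methyl-1-[(2R)-2-methyloxiran-2-yl]pent-4-en-1-ol; 26 dichlorodiisopropylsilane; 18 (3R,5Z,8S)-9-{[(4-methoxybenzyl)oxy]methyl}-5-methyl-8-[(phenylsulfonyl)methyl]deca-1,5,9-trien-3-ol
Product: 28 mixed diisopropylsilylene acetal of 18 (through O6) and 25 (through O11), via chlorosilane 27 (not isolated)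
Conditions: 26 (3 equiv), imidazole, CH2Cl2, 0 °C, excess 26 removed in vacuo; then 18, imidazole, DMAP (cat.), DMF, rt
Reagents that add atoms: none
Why: stepwise silylation; the hindered alcohol 25 is loaded first on excess dichlorosilane so that no symmetrical silaketal forms, and the less hindered allylic alcohol 18 then displaces the remaining chloride.

Step 19
Reactants: 28 mixed diisopropylsilylene acetal of 18 and 25
Product: 29 nine-membered (7Z)-1,3-dioxa-2-silacycle (C7=C8 closed; sulfone arm on C6 and methyloxiranyl group on C11 unchanged)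
Conditions: second-generation Hoveyda–Grubbs catalyst RuCl2(H2IMes)(=CH-C6H4-2-OiPr) (2 × 10 mol %), toluene (2 mM), 90 °C, argon sparge
Reagents that add atoms: none
Why: The ruthenium alkylidene should load on the monosubstituted C7 vinyl group, add to the 1,1-disubstituted C8 alkene and release ethene through the metallacyclobutane to leave the C7=C8 bond. The closest known reaction type is temporary silicon-tethered ring-closing metathesis of mixed dialkoxysilanes, established for seven- and eight-membered rings; a nine-membered ring with a trisubstituted alkene extends the ring size within the same substrate class. The ring that closes is the nine-membered 1,3-dioxa-2-silacycle (Si, O, C6, C7, C8, C9, C10, C11, O), formed by metathesis of two terminal alkenes held 1,6 by the O–Si–O bridge, whose two isopropyl groups favour the folded rotamers. No stereocentre is formed; a ring of this size holds only a cis ring alkene, so C6 and C9 should end cis (7Z). Site selectivity is needed against the trisubstituted 3,4-alkene, which this catalyst does not engage, and against the C15 methylene, whose union with C7 would give an eight-membered carbocycle; that methylene is flanked by the branched C1 and the C16 ether and should react far more slowly than the unhindered methallyl terminus at C8. High dilution and removal of ethene should hold back dimerisation.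

Step 20
Reactants: 29 nine-membered (7Z)-1,3-dioxa-2-silacycle
Product: 31 silylene-bridged fourteen-membered carbocycle (C13–C14 closed; C12 tertiary alcohol; C14 phenylsulfonyl as both epimers), via lithiated sulfone 30 (not isolated)
Conditions: LiN(iPr)2 (1.2 equiv), THF (3 mM), −78 °C; DMPU, −78 °C to rt; H2O
Reagents that add atoms: none
Why: intramolecular alkylation of a sulfone-stabilised carbanion by a terminal epoxide, the carbanion–epoxide closure long used for fourteen-membered cembrane rings; attack at the unsubstituted oxirane carbon C13 (14-exo-tet) leaves the C12–O bond and its configuration intact, and the C14 epimers converge in step 21.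

Step 21
Reactants: 31 silylene-bridged fourteen-membered carbocycle (C14 sulfone)
Product: 32 desulfonylated carbocycle (C14 methylene)
Conditions: Na/Hg (6 %), Na2HPO4, MeOH/THF, −20 °C
Reagents that add atoms: none
Why: reductive desulfonylation by electron transfer; no leaving group sits β to C14, so elimination cannot compete, and the benzyl-type ether and the silaketal should tolerate the buffered medium.

Step 22
Reactants: 32 desulfonylated carbocycle
Product: 33 allylic alcohol (free C16–OH)
Conditions: DDQ, CH2Cl2/pH 7 buffer 10:1, 0 °C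
Reagents that add atoms: none
Why: oxidative cleavage of the 4-methoxybenzyl ether via the benzylic cation and hemiacetal; it is orthogonal to the silicon bridge, which a fluoride-labile group at C16 would not have been.

Step 23
Reactants: 33 allylic alcohol
Product: 34 enal (C16 aldehyde)
Conditions: TEMPO (10 mol %), PhI(OAc)2, CH2Cl2, rt
Reagents that add atoms: none
Why: oxoammonium oxidation selective for the primary allylic alcohol; the tertiary C12 hydroxyl cannot be oxidised.

Step 24
Reactants: 34 enal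
Product: 35 seco acid (C16 carboxylic acid; C12–OH free)
Conditions: NaClO2, NaH2PO4, 2-methyl-2-butene, t-BuOH/H2O, 0 °C
Reagents that add atoms: sodium chlorite, [Na+].[O-]Cl=O
Why: Pinnick oxidation; the scavenger alkene intercepts hypochlorous acid before it can reach the trisubstituted ring alkenes.

Step 25
Reactants: 35 seco acid
Product: 37 silylene-protected seven-membered lactone (C16(=O)–O12), via mixed anhydride 36 (not isolated)
Conditions: 2,4,6-Cl3C6H2COCl, Et3N, THF, rt; then DMAP, toluene (5 mM), 80 °C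
Reagents that add atoms: none
Why: Yamaguchi lactonisation; DMAP turns the mixed anhydride into the acylpyridinium, which is attacked by the only free hydroxyl (tertiary C12–OH, held seven atoms away by the carbocycle), and C12 keeps its configuration because its C–O bond is not broken.

Step 26
Reactants: 37 silylene-protected lactone
Product: 38 (3R,4S)-3,4-epoxide of 37
Conditions: D-fructose-derived Shi ketone (30 mol %), KHSO5 (as Oxone), K2CO3, Bu4NHSO4, MeCN/dimethoxymethane/aq. Na2B4O7 buffer (pH 10.5), 0 °C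
Reagents that add atoms: potassium peroxymonosulfate, [K+].[O-]S(=O)(=O)OO
Why: Shi epoxidation; the chiral dioxirane should take the most electron-rich and least shielded alkene (C3=C4; C7=C8 lies beside the silyloxy carbon inside the diisopropylsilyl-bridged ring and C15=C17 is an acrylate) through the spiro transition state that, for trisubstituted alkenes, puts oxygen on the face giving (3R,4S), the Z geometry becoming the cis relation of C2 and C5.

Step 27
Reactants: 38 (3R,4S)-3,4-epoxide of 37
Product: 39 CNP0250657.1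
Conditions: Bu4NF/AcOH (1:1), THF, 0 °C to rt
Reagents that add atoms: none
Why: buffered fluoride cleaves both Si–O bonds of the silylene while the oxirane, the β-hydroxy epoxide array and the α-methylene lactone should survive the near-neutral medium.

**Compound list**

1 | 2,3-dibromopropene | C=C(Br)CBr | starting material
2 | 4-methoxybenzyl alcohol | COc1ccc(CO)cc1 | starting material
3 | 1-{[(2-bromoprop-2-en-1-yl)oxy]methyl}-4-methoxybenzene | C=C(Br)COCc1ccc(OC)cc1 | intermediate
4 | 2-{3-[(4-methoxybenzyl)oxy]prop-1-en-2-yl}-4,4,5,5-tetramethyl-1,3,2-dioxaborolane | C=C(COCc1ccc(OC)cc1)B1OC(C)(C)C(C)(C)O1 | intermediate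
5 | (tert-butyldimethylsilyloxy)acetaldehyde | CC(C)(C)[Si](C)(C)OCC=O | starting material
6 | ethyl (triphenylphosphoranylidene)acetate | CCOC(=O)C=P(c1ccccc1)(c1ccccc1)c1ccccc1 | starting material
7 | ethyl (E)-4-[(tert-butyldimethylsilyl)oxy]but-2-enoate | CCOC(=O)/C=C/CO[Si](C)(C)C(C)(C)C | intermediate
8 | ethyl (3S)-3-{[(tert-butyldimethylsilyl)oxy]methyl}-4-{[(4-methoxybenzyl)oxy]methyl}pent-4-enoate | CC(C)(C)[Si](C)(C)OC[C@H](C(=C)COCc1ccc(OC)cc1)CC(=O)OCC | intermediate
9 | (3S)-3-{[(tert-butyldimethylsilyl)oxy]methyl}-4-{[(4-methoxybenzyl)oxy]methyl}pent-4-enal | CC(C)(C)[Si](C)(C)OC[C@H](C(=C)COCc1ccc(OC)cc1)CC=O | intermediate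
10 | (5S)-5-{[(tert-butyldimethylsilyl)oxy]methyl}-6-{[(4-methoxybenzyl)oxy]methyl}-2-methylhepta-1,6-dien-3-ol, both C3 epimers | CC(C)(C)[Si](C)(C)OC[C@H](C(=C)COCc1ccc(OC)cc1)CC(O)C(C)=C | intermediate
11 | tributyl{[((5S)-5-{[(tert-butyldimethylsilyl)oxy]methyl}-6-{[(4-methoxybenzyl)oxy]methyl}-2-methylhepta-1,6-dien-3-yl)oxy]methyl}stannane | CC(C)(C)[Si](C)(C)OC[C@H](C(=C)COCc1ccc(OC)cc1)CC(OC[Sn](CCCC)(CCCC)CCCC)C(C)=C | intermediate
12 | lithiomethyl ether of 10 (α-alkoxymethyllithium) | CC(C)(C)[Si](C)(C)OC[C@H](C(=C)COCc1ccc(OC)cc1)CC(OC[Li])C(C)=C | intermediate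
13 | (3Z,6S)-6-{[(tert-butyldimethylsilyl)oxy]methyl}-7-{[(4-methoxybenzyl)oxy]methyl}-3-methylocta-3,7-dien-1-ol | CC(C)(C)[Si](C)(C)OC[C@H](C(=C)COCc1ccc(OC)cc1)C/C=C(/C)CCO | intermediate
14 | (3Z,6S)-6-{[(tert-butyldimethylsilyl)oxy]methyl}-7-{[(4-methoxybenzyl)oxy]methyl}-3-methylocta-3,7-dienal | CC(C)(C)[Si](C)(C)OC[C@H](C(=C)COCc1ccc(OC)cc1)C/C=C(/C)CC=O | intermediate
15 | (3R,5Z,8S)-8-{[(tert-butyldimethylsilyl)oxy]methyl}-9-{[(4-methoxybenzyl)oxy]methyl}-5-methyldeca-1,5,9-trien-3-ol | CC(C)(C)[Si](C)(C)OC[C@H](C(=C)COCc1ccc(OC)cc1)C/C=C(/C)C[C@H](C=C)O | intermediate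
16 | (2S,4Z,7R)-2-{3-[(4-methoxybenzyl)oxy]prop-1-en-2-yl}-5-methylnona-4,8-diene-1,7-diol | OC[C@H](C(=C)COCc1ccc(OC)cc1)C/C=C(/C)C[C@H](C=C)O | intermediate
17 | (3R,5Z,8S)-8-(iodomethyl)-9-{[(4-methoxybenzyl)oxy]methyl}-5-methyldeca-1,5,9-trien-3-ol | IC[C@H](C(=C)COCc1ccc(OC)cc1)C/C=C(/C)C[C@H](C=C)O | intermediate
18 | (3R,5Z,8S)-9-{[(4-methoxybenzyl)oxy]methyl}-5-methyl-8-[(phenylsulfonyl)methyl]deca-1,5,9-trien-3-ol (fragment A; C1 S, C6 R, 3Z in the numbering used here) | O=S(=O)(c1ccccc1)C[C@H](C(=C)COCc1ccc(OC)cc1)C/C=C(/C)C[C@H](C=C)O | intermediate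
19 | 4-bromo-2-methylbut-1-ene | C=C(C)CCBr | starting material
20 | methacrolein | C=C(C)C=O | starting material
21 | (3-methylbut-3-en-1-yl)magnesium bromide | C=C(C)CC[Mg]Br | intermediate
22 | 2,6-dimethylhepta-1,6-dien-3-ol (racemic) | C=C(C)CCC(O)C(C)=C | intermediate
23 | (1S)-4-methyl-1-[(2R)-2-methyloxiran-2-yl]pent-4-en-1-ol | O[C@@H](CCC(C)=C)[C@@]1(C)CO1 | intermediate
24 | (1R)-4-methyl-1-[(2R)-2-methyloxiran-2-yl]pent-4-en-1-yl 4-nitrobenzoate | O=C(O[C@H](CCC(C)=C)[C@@]1(C)CO1)c1ccc(cc1)[N+](=O)[O-] | intermediate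
25 | (1R)-4-methyl-1-[(2R)-2-methyloxiran-2-yl]pent-4-en-1-ol (fragment B; C11 R, C12 R) | O[C@H](CCC(C)=C)[C@@]1(C)CO1 | intermediate
26 | dichlorodiisopropylsilane | CC(C)[Si](Cl)(Cl)C(C)C | starting material
27 | chloro(diisopropyl){[(1R)-4-methyl-1-[(2R)-2-methyloxiran-2-yl]pent-4-en-1-yl]oxy}silane | Cl[Si](C(C)C)(C(C)C)O[C@H](CCC(C)=C)[C@@]1(C)CO1 | intermediate
28 | mixed diisopropylsilylene acetal of 18 (through O6) and 25 (through O11); (1S,3Z,6R,11R,12R) | O=S(=O)(c1ccccc1)C[C@H](C(=C)COCc1ccc(OC)cc1)C/C=C(/C)C[C@H](C=C)O[Si](C(C)C)(C(C)C)O[C@H](CCC(C)=C)[C@@]1(C)CO1 | intermediate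
29 | nine-membered 2,2-diisopropyl-1,3-dioxa-2-silacycle with the Z C7=C8 alkene (ring: Si, O, C6, C7, C8, C9, C10, C11, O); C6 carries the C1–C5 chain with C14 sulfone and C16 4-methoxybenzyl ether, C11 carries the (R)-2-methyloxiran-2-yl group; (1S,3Z,6R,7Z,11R,12R) | O=S(=O)(c1ccccc1)C[C@H](C(=C)COCc1ccc(OC)cc1)C/C=C(/C)C[C@H]2O[Si](C(C)C)(C(C)C)O[C@H](CC/C(C)=C\2)[C@@]1(C)CO1 | intermediate
30 | C14-lithio derivative of 29 | [Li]C(S(=O)(=O)c1ccccc1)[C@H](C(=C)COCc1ccc(OC)cc1)C/C=C(/C)C[C@H]2O[Si](C(C)C)(C(C)C)O[C@H](CC/C(C)=C\2)[C@@]1(C)CO1 | intermediate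
31 | 6,11-O-diisopropylsilylene-bridged fourteen-membered carbocycle: C13–C14 closed, C12 tertiary alcohol, C14 phenylsulfonyl (both epimers), C16 4-methoxybenzyl ether; (1S,3Z,6R,7Z,11R,12R) | O=S(=O)(c1ccccc1)C3[C@H](C(=C)COCc1ccc(OC)cc1)C/C=C(/C)C[C@H]2O[Si](C(C)C)(C(C)C)O[C@H](CC/C(C)=C\2)[C@](C)(O)C3 | intermediate
32 | 31 without the sulfonyl group (C14 methylene) | C1[C@H](C(=C)COCc3ccc(OC)cc3)C/C=C(/C)C[C@H]2O[Si](C(C)C)(C(C)C)O[C@H](CC/C(C)=C\2)[C@](C)(O)C1 | intermediate
33 | allylic alcohol: 32 with free C16–OH | C1[C@H](C(=C)CO)C/C=C(/C)C[C@H]2O[Si](C(C)C)(C(C)C)O[C@H](CC/C(C)=C\2)[C@](C)(O)C1 | intermediate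
34 | enal: C16 aldehyde | C1[C@H](C(=C)C=O)C/C=C(/C)C[C@H]2O[Si](C(C)C)(C(C)C)O[C@H](CC/C(C)=C\2)[C@](C)(O)C1 | intermediate
35 | seco acid: C16 carboxylic acid, C12–OH free | C1[C@H](C(=C)C(=O)O)C/C=C(/C)C[C@H]2O[Si](C(C)C)(C(C)C)O[C@H](CC/C(C)=C\2)[C@](C)(O)C1 | intermediate
36 | mixed anhydride of 35 with 2,4,6-trichlorobenzoic acid | C1[C@H](C(=C)C(=O)OC(=O)c3c(Cl)cc(Cl)cc3Cl)C/C=C(/C)C[C@H]2O[Si](C(C)C)(C(C)C)O[C@H](CC/C(C)=C\2)[C@](C)(O)C1 | intermediate
37 | 6,11-O-diisopropylsilylene-protected α-methylene seven-membered lactone (C16(=O)–O12); (1S,3Z,6R,7Z,11R,12R) | C=C1C(=O)O[C@]2(C)CC[C@H]1C/C=C(/C)C[C@H]3O[Si](C(C)C)(C(C)C)O[C@@H]2CC/C(C)=C\3 | intermediate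
38 | (3R,4S)-3,4-epoxide of 37 | C=C1C(=O)O[C@]2(C)CC[C@H]1C[C@H]4O[C@@]4(C)C[C@H]3O[Si](C(C)C)(C(C)C)O[C@@H]2CC/C(C)=C\3 | intermediate
39 | CNP0250657.1, (1S,3R,4S,6R,7Z,11R,12R) | C=C1C(=O)O[C@]2(C)CC[C@H]1C[C@H]1O[C@@]1(C)C[C@@H](O)/C=C(/C)CC[C@H]2O | target

**Step count and risks**

Total: 27 steps. Longest linear sequence: 22 steps (1, 2, 4 to 13, 18 to 27).

Steps most likely to fail:

Step 19. The nine-membered closure onto a 1,1-disubstituted alkene may be slower than catalyst decay, the C7 alkylidene may instead close onto the C15 methylene, or the diene may oligomerise. Fallback: invert the order of the two ring closures. Compound 28 is deprotonated with LiN(iPr)2 in THF/DMPU at high dilution, so that the sulfone carbanion opens the oxirane while the chain is still free, giving the thirteen-membered macrocyclic silaketal F1 (ring through C13–C14 and the O–Si–O bridge). The same ruthenium catalyst then joins the C7 vinyl and C8 methallyl groups, now held across that ring, and the route is rejoined at 31.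

Step 25. Acylation of the tertiary C12 hydroxyl by the acrylic acylpyridinium may be slower than dimerisation or than conjugate addition of DMAP. Fallback: replace nucleophilic catalysis on a mixed anhydride by thiophilic activation of an isolated thioester. Acid 35 is converted with 2,2'-dipyridyl disulfide and PPh3 into the S-(pyridin-2-yl) thioester F2, and silver triflate (AgOSO2CF3) in toluene at rt then drives the silver-assisted Corey–Nicolaou-type lactonisation onto the hindered alcohol, rejoining the route at 37.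

Step 26. The bicyclic macrocycle may expose only one face of C3=C4 and so override the catalyst, or oxygen transfer to C7=C8 may compete. Fallback: deliver the oxygen from O6 instead. The silylene of 37 is removed with HF·pyridine (buffered with pyridine) to give the diol lactone F3. The less hindered allylic C6 hydroxyl is converted with Boc2O/DMAP into the tert-butyl carbonate F4, which also deactivates C7=C8. IBr in toluene at −85 °C then gives the six-membered cyclic iodocarbonate F5, with the carbonate oxygen on C4 syn to O6 and iodine anti on C3. Brief treatment with K2CO3 in MeOH at 0 °C opens the carbonate and closes the oxirane with inversion at C3, arriving directly at 39.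

Further compounds
F1 | step 19 | thirteen-membered macrocyclic silaketal from 28: C13–C14 closed, C12 tertiary alcohol, C14 phenylsulfonyl, C7 vinyl and C8 methallyl terminus still open | O=S(=O)(c1ccccc1)C3[C@H](C(=C)COCc1ccc(OC)cc1)C/C=C(/C)C[C@H](C=C)O[Si](C(C)C)(C(C)C)O[C@H](CCC(C)=C)[C@](C)(O)C3
F2 | step 25 | S-(pyridin-2-yl) thioester of acid 35 | C1[C@H](C(=C)C(=O)Sc3ccccn3)C/C=C(/C)C[C@H]2O[Si](C(C)C)(C(C)C)O[C@H](CC/C(C)=C\2)[C@](C)(O)C1
F3 | step 26 | diol lactone: 37 without the silylene (free C6–OH and C11–OH) | C=C1C(=O)O[C@]2(C)CC[C@H]1C/C=C(/C)C[C@@H](O)/C=C(/C)CC[C@H]2O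
F4 | step 26 | C6 tert-butyl carbonate of F3 | C=C1C(=O)O[C@]2(C)CC[C@H]1C/C=C(/C)C[C@@H](OC(=O)OC(C)(C)C)/C=C(/C)CC[C@H]2O
F5 | step 26 | cyclic iodocarbonate: six-membered carbonate bridging O6 and O4, iodine on C3, C11–OH free | C=C1C(=O)O[C@]2(C)CC[C@H]1C[C@H](I)[C@]3(C)C[C@@H](OC(=O)O3)/C=C(/C)CC[C@H]2O
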